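**Plan**

- Retrosynthetic cuts, in order: the seven O–benzyl bonds together with C2–H/C3–H of the upper unit (a flav-2-ene); C4–H (a planar 2,4-diaryl-1-benzopyrylium ion); the interflavan bond C4–C8 (flavone carbonyl plus C8-metalated epicatechin); O1–C8a of the upper ring C (a 1,3-diketone carrying fluoride on C8a); C2–C3 (Claisen acylation).
- Enabling feature: in the upper unit C8a of ring A is ortho to C4a, the carbon that carries C4, and C2 carries an aryl group. At the 1,3-diketone oxidation level the C4 carbonyl therefore activates a C8a–F bond for addition–elimination, and the enolate oxygen on C2 sits six atoms from C8a.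
- Forward order: ring A ketone and ring B acyl chloride give the diketone; ring C is closed flat as the flavone; the lower unit is attached at C4 through its C8 aryllithium; the helper carbonyl oxygen leaves as water; hydride goes to C4; hydrogen goes across C2=C3 while all benzyl groups fall off.
- Stereochemistry: C2 and C3 of the lower unit come from (−)-epicatechin. C4 of the upper unit is set by chiral-phosphate-controlled hydride transfer to the planar cation, on which both carbinol epimers converge. C2 is set by hydrogenation anti to the C4 aryl group, giving the 2,4-cis (2S,4S) flavan.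

Key step: step 6

Remark: the sense of induction in step 8 is to be found in a first screen of the two enantiomers of the phosphoric acid; the one that delivers 14 is then used.

**Route**

Step 1
Reactants: 1 (−)-epicatechin
Product: 2 (2R,3R)-5,7-bis(benzyloxy)-2-[3,4-bis(benzyloxy)phenyl]chroman-3-ol
Conditions: BnBr (4.4 equiv), K2CO3, DMF, 0 °C to rt
Reagents that add atoms: benzyl bromide, BrCc1ccccc1
Why: Williamson etherification in which K2CO3 ionises only the four phenols, so the secondary C3 alcohol should stay free and no stereocentre is touched.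

Step 2
Reactants: 2 (2R,3R)-5,7-bis(benzyloxy)-2-[3,4-bis(benzyloxy)phenyl]chroman-3-ol
Product: 3 (2R,3R)-3,5,7-tris(benzyloxy)-2-[3,4-bis(benzyloxy)phenyl]chromane
Conditions: NaH, BnBr, n-Bu4NI (cat.), THF/DMF, 0 °C to rt
Reagents that add atoms: benzyl bromide, BrCc1ccccc1
Why: Williamson etherification of the remaining alcohol through its sodium alkoxide, which removes the last acidic proton before the organolithium chemistry of step 7; with all phenols capped, C2 and C3 should not epimerise.

Step 3
Reactants: 3 (2R,3R)-3,5,7-tris(benzyloxy)-2-[3,4-bis(benzyloxy)phenyl]chromane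
Product: 4 (2R,3R)-3,5,7-tris(benzyloxy)-2-[3,4-bis(benzyloxy)phenyl]-8-bromochromane
Conditions: NBS (1.0 equiv), CH2Cl2, −78 °C to rt
Reagents that add atoms: N-bromosuccinimide, O=C1CCC(=O)N1Br
Why: Electrophilic aromatic bromination of the phloroglucinol-type ring A, which is far more nucleophilic than ring B; C8 (between one benzyloxy group and the ring oxygen) should react before C6 (between two benzyloxy groups), the usual regiochemistry of O-benzylated flavan-3-ols with one equivalent of reagent.

Step 4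
Reactants: 5 1-(2-fluoro-4-hydroxyphenyl)ethan-1-one
Product: 6 1-[4-(benzyloxy)-2-fluorophenyl]ethan-1-one
Conditions: BnBr, K2CO3, acetone, reflux
Reagents that add atoms: benzyl bromide, BrCc1ccccc1
Why: Williamson etherification of the phenol; the aryl fluoride is not displaced by carbonate or phenoxide under these conditions.

Step 5
Reactants: 6 1-[4-(benzyloxy)-2-fluorophenyl]ethan-1-one; 7 4-(benzyloxy)benzoyl chloride
Product: 8 1-[4-(benzyloxy)-2-fluorophenyl]-3-[4-(benzyloxy)phenyl]propane-1,3-dione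
Conditions: LiHMDS (2.2 equiv), THF, −78 °C; then 7, −78 to 0 °C; aq. HCl work-up
Reagents that add atoms: none
Why: Crossed Claisen-type C-acylation of the lithium enolate of 6 by the acyl chloride (forms C2–C3); the second equivalent of base deprotonates the diketone as it forms, which suppresses O-acylation and double acylation, and at low temperature the fluoride is not displaced.

Step 6
Reactants: 8 1-[4-(benzyloxy)-2-fluorophenyl]-3-[4-(benzyloxy)phenyl]propane-1,3-dione
Product: 10 7-(benzyloxy)-2-[4-(benzyloxy)phenyl]-4H-chromen-4-one, via potassium enolate 9 (not isolated)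
Conditions: K2CO3, DMF, 110 °C
Reagents that add atoms: none
Why: Carbonate converts 8 into enolate 9, whose C2-bound oxygen adds to C8a, the fluorine-bearing carbon ortho to the C4 carbonyl, and fluoride then leaves (addition–elimination, SNAr). The closest known reaction type is the ring closure of 1-(2-halophenyl)-1,3-dicarbonyl compounds to chromones and 4-quinolones (cycloaracylation, oxygen variant). Ring C closes in a 6-exo-trig mode onto the arene; closure through C3 or through the C4-bound oxygen would need a four-membered ring, which secures O-arylation and the regiochemistry. No stereocentre is formed: the step delivers ring C flat and at the flavone oxidation level, so that C4 remains a carbonyl for attaching the lower unit and C4 and C2 can afterwards be set on a planar ring. The selectivity needed is displacement of the single aryl fluoride without harm to the benzyl ethers, secured by the ortho-acyl activation that only C8a has.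

Step 7
Reactants: 4 (2R,3R)-3,5,7-tris(benzyloxy)-2-[3,4-bis(benzyloxy)phenyl]-8-bromochromane; 10 7-(benzyloxy)-2-[4-(benzyloxy)phenyl]-4H-chromen-4-one
Product: 12 7-(benzyloxy)-2-[4-(benzyloxy)phenyl]-4-[(2R,3R)-3,5,7-tris(benzyloxy)-2-[3,4-bis(benzyloxy)phenyl]chroman-8-yl]-4H-chromen-4-ol (C4 epimer mixture), via aryllithium 11 (not isolated)
Conditions: n-BuLi, THF, −78 °C; then 10, −78 to −20 °C; H2O quench, crude product used directly
Reagents that add atoms: none
Why: Bromine–lithium exchange at C8 of the lower unit followed by 1,2-addition of the aryllithium to the flavone carbonyl (the classical entry to 4-arylflavylium precursors; the flavone has no enolisable hydrogen and C2 is blocked against conjugate addition); the carbinol centre C4 forms unselectively, which does not matter because it is planarised in step 8.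

Step 8
Reactants: 12 7-(benzyloxy)-2-[4-(benzyloxy)phenyl]-4-[(2R,3R)-3,5,7-tris(benzyloxy)-2-[3,4-bis(benzyloxy)phenyl]chroman-8-yl]-4H-chromen-4-ol (C4 epimer mixture)
Product: 14 (4S)-7-(benzyloxy)-2-[4-(benzyloxy)phenyl]-4-[(2R,3R)-3,5,7-tris(benzyloxy)-2-[3,4-bis(benzyloxy)phenyl]chroman-8-yl]-4H-chromene, via benzopyrylium ion 13 (not isolated)
Conditions: diethyl 2,6-dimethyl-1,4-dihydropyridine-3,5-dicarboxylate (Hantzsch ester, 1.2 equiv), 3,3'-bis(2,4,6-triisopropylphenyl)-1,1'-binaphthyl-2,2'-diyl hydrogen phosphate (10 mol %, the enantiomer that leads to the 4S chromene), 4 Å molecular sieves, toluene, −20 °C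
Reagents that add atoms: none
Why: Both C4 epimers of 12 should lose water under the phosphoric acid to the same planar 2,4-diaryl-1-benzopyrylium ion 13 paired with the chiral phosphate, and the Hantzsch ester then delivers hydride to C4 on the face left open by the anion (chiral-anion-directed transfer hydrogenation of benzopyrylium ions to 4H-chromenes; stereoconvergent and catalyst-controlled, setting C4 as S).

Step 9
Reactants: 14 (4S)-7-(benzyloxy)-2-[4-(benzyloxy)phenyl]-4-[(2R,3R)-3,5,7-tris(benzyloxy)-2-[3,4-bis(benzyloxy)phenyl]chroman-8-yl]-4H-chromene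
Product: 15 (2R,3R)-2-(3,4-dihydroxyphenyl)-8-[(2S,4S)-7-hydroxy-2-(4-hydroxyphenyl)chroman-4-yl]chromane-3,5,7-triol
Conditions: H2 (1 atm), Pd(OH)2/C, THF/MeOH, rt
Reagents that add atoms: none
Why: Heterogeneous syn-addition of hydrogen to the C2=C3 enol ether should occur on the face opposite the bulky C4 aryl group (the lower unit), so that C2–H and C4–H end up cis (C2 = S, the 2,4-cis flavan), while the seven benzyl ethers are removed by hydrogenolysis in the same operation.

**Compound list**

1 | (−)-epicatechin, (2R,3R)-2-(3,4-dihydroxyphenyl)chromane-3,5,7-triol | Oc1cc(O)c2c(c1)O[C@H](c1ccc(O)c(O)c1)[C@H](O)C2 | starting material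
2 | (2R,3R)-5,7-bis(benzyloxy)-2-[3,4-bis(benzyloxy)phenyl]chroman-3-ol | c1ccccc1COc1cc(OCc2ccccc2)c2c(c1)O[C@H](c1ccc(OCc3ccccc3)c(OCc3ccccc3)c1)[C@H](O)C2 | intermediate
3 | (2R,3R)-3,5,7-tris(benzyloxy)-2-[3,4-bis(benzyloxy)phenyl]chromane | c1ccccc1COc1cc(OCc2ccccc2)c2c(c1)O[C@H](c1ccc(OCc3ccccc3)c(OCc3ccccc3)c1)[C@H](OCc1ccccc1)C2 | intermediate
4 | (2R,3R)-3,5,7-tris(benzyloxy)-2-[3,4-bis(benzyloxy)phenyl]-8-bromochromane | c1ccccc1COc1cc(OCc2ccccc2)c2c(c1Br)O[C@H](c1ccc(OCc3ccccc3)c(OCc3ccccc3)c1)[C@H](OCc1ccccc1)C2 | intermediate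
5 | 1-(2-fluoro-4-hydroxyphenyl)ethan-1-one | CC(=O)c1ccc(O)cc1F | starting material
6 | 1-[4-(benzyloxy)-2-fluorophenyl]ethan-1-one | CC(=O)c1ccc(OCc2ccccc2)cc1F | intermediate
7 | 4-(benzyloxy)benzoyl chloride | O=C(Cl)c1ccc(OCc2ccccc2)cc1 | starting material
8 | 1-[4-(benzyloxy)-2-fluorophenyl]-3-[4-(benzyloxy)phenyl]propane-1,3-dione | O=C(CC(=O)c1ccc(OCc2ccccc2)cc1)c1ccc(OCc2ccccc2)cc1F | intermediate
9 | potassium enolate of 8 (oxygen on the carbon bearing the 4-benzyloxyphenyl group; not isolated) | [K+].[O-]C(=CC(=O)c1ccc(OCc2ccccc2)cc1F)c1ccc(OCc2ccccc2)cc1 | intermediate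
10 | 7-(benzyloxy)-2-[4-(benzyloxy)phenyl]-4H-chromen-4-one (7,4'-di-O-benzylflavone) | O=c1cc(-c2ccc(OCc3ccccc3)cc2)oc2cc(OCc3ccccc3)ccc12 | intermediate
11 | [(2R,3R)-3,5,7-tris(benzyloxy)-2-[3,4-bis(benzyloxy)phenyl]chroman-8-yl]lithium (not isolated) | c1ccccc1COc1cc(OCc2ccccc2)c2c(c1[Li])O[C@H](c1ccc(OCc3ccccc3)c(OCc3ccccc3)c1)[C@H](OCc1ccccc1)C2 | intermediate
12 | 7-(benzyloxy)-2-[4-(benzyloxy)phenyl]-4-[(2R,3R)-3,5,7-tris(benzyloxy)-2-[3,4-bis(benzyloxy)phenyl]chroman-8-yl]-4H-chromen-4-ol, mixture of C4 epimers | c1ccccc1COc1ccc(C2=CC(O)(c3c(OCc5ccccc5)cc(OCc5ccccc5)c4c3O[C@H](c3ccc(OCc5ccccc5)c(OCc5ccccc5)c3)[C@H](OCc5ccccc5)C4)c3ccc(OCc5ccccc5)cc3O2)cc1 | intermediate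
13 | 7-(benzyloxy)-2-[4-(benzyloxy)phenyl]-4-[(2R,3R)-3,5,7-tris(benzyloxy)-2-[3,4-bis(benzyloxy)phenyl]chroman-8-yl]-1-benzopyrylium ion, counter-ion the chiral phosphate (not isolated) | c1ccccc1COc1ccc(-c2cc(-c3c(OCc5ccccc5)cc(OCc5ccccc5)c4c3O[C@H](c3ccc(OCc5ccccc5)c(OCc5ccccc5)c3)[C@H](OCc5ccccc5)C4)c3ccc(OCc5ccccc5)cc3[o+]2)cc1 | intermediate
14 | (4S)-7-(benzyloxy)-2-[4-(benzyloxy)phenyl]-4-[(2R,3R)-3,5,7-tris(benzyloxy)-2-[3,4-bis(benzyloxy)phenyl]chroman-8-yl]-4H-chromene | c1ccccc1COc1ccc(C2=C[C@H](c3c(OCc5ccccc5)cc(OCc5ccccc5)c4c3O[C@H](c3ccc(OCc5ccccc5)c(OCc5ccccc5)c3)[C@H](OCc5ccccc5)C4)c3ccc(OCc5ccccc5)cc3O2)cc1 | intermediate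
15 | (2R,3R)-2-(3,4-dihydroxyphenyl)-8-[(2S,4S)-7-hydroxy-2-(4-hydroxyphenyl)chroman-4-yl]chromane-3,5,7-triol | Oc1ccc([C@@H]2C[C@H](c3c(O)cc(O)c4c3O[C@H](c3ccc(O)c(O)c3)[C@H](O)C4)c3ccc(O)cc3O2)cc1 | target

**Step count and risks**

Total step count: 9. Longest linear sequence: 6 steps (steps 1, 2, 3, 7, 8, 9 from epicatechin; equally steps 4, 5, 6, 7, 8, 9 from ketone 5).

Steps most likely to fail:

Step 8. What may go wrong is insufficient face discrimination in the hydride transfer, because C4 of the cation is flanked above and below by the ortho substituents of the twisted lower-unit ring; hydride may also be delivered to C2 instead of C4. The fallback gives up catalyst control for separation with recycling and sets out from 12. Treatment with HBF4·OEt2 in Et2O should precipitate the 2,4-diaryl-1-benzopyrylium tetrafluoroborate F1. Reduction with NaBH4 in MeCN/MeOH at −40 °C should give 14 together with its C4 epimer, the (4R)-4H-chromene F2. The two are diastereomers, since the lower unit is enantiopure, and are separated by chromatography. F2 is returned to F1 by hydride abstraction with trityl tetrafluoroborate and reduced again. The fallback comes back to the route at 14.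

Step 7. What may go wrong is consumption of the aryllithium by lateral metalation or Wittig-type rearrangement of the neighbouring benzyl ether, or slow 1,2-addition of this hindered nucleophile to the vinylogous ester carbonyl. The fallback needs no organometallic and sets out from 3 and 10, so step 3 is not required. Tf2O in CH2Cl2 (−78 to 0 °C) turns 10 into its 4-triflyloxybenzopyrylium ion, which is attacked by C8 of 3 in a Friedel–Crafts manner. Loss of triflate gives the 4-aryl-1-benzopyrylium trifluoromethanesulfonate F3. Aqueous NaHCO3 converts it into the pseudobase, the 2-hydroxy-2H-chromene F4. Under the conditions of step 8, F4 ionises to 13 exactly as 12 does, so the fallback comes back to the route at 14.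

Step 9. What may go wrong is erosion of the cis selectivity, or hydrogenolytic opening of the benzylic C2–O1 bond, while alkene saturation and sevenfold debenzylation run in one flask. The fallback separates the two events and sets out from 14. Ionic hydrogenation (Et3SiH, CF3CO2H, CH2Cl2, −40 °C) protonates C3 and delivers hydride to the C2 oxocarbenium ion anti to the C4 aryl group. This should give the hepta-O-benzyl 2,4-cis flavan F5, which is also the thermodynamically preferred diequatorial isomer. Short hydrogenolysis of F5 (H2, Pd/C, EtOAc/MeOH, rt) then gives 15, where the fallback comes back to the route.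

Further compounds
F1 | step 8 | 7-(benzyloxy)-2-[4-(benzyloxy)phenyl]-4-[(2R,3R)-3,5,7-tris(benzyloxy)-2-[3,4-bis(benzyloxy)phenyl]chroman-8-yl]-1-benzopyrylium tetrafluoroborate | c1ccccc1COc1ccc(-c2cc(-c3c(OCc5ccccc5)cc(OCc5ccccc5)c4c3O[C@H](c3ccc(OCc5ccccc5)c(OCc5ccccc5)c3)[C@H](OCc5ccccc5)C4)c3ccc(OCc5ccccc5)cc3[o+]2)cc1.F[B-](F)(F)F
F2 | step 8 | (4R)-7-(benzyloxy)-2-[4-(benzyloxy)phenyl]-4-[(2R,3R)-3,5,7-tris(benzyloxy)-2-[3,4-bis(benzyloxy)phenyl]chroman-8-yl]-4H-chromene (C4 epimer of 14) | c1ccccc1COc1ccc(C2=C[C@@H](c3c(OCc5ccccc5)cc(OCc5ccccc5)c4c3O[C@H](c3ccc(OCc5ccccc5)c(OCc5ccccc5)c3)[C@H](OCc5ccccc5)C4)c3ccc(OCc5ccccc5)cc3O2)cc1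
F3 | step 7 | 7-(benzyloxy)-2-[4-(benzyloxy)phenyl]-4-[(2R,3R)-3,5,7-tris(benzyloxy)-2-[3,4-bis(benzyloxy)phenyl]chroman-8-yl]-1-benzopyrylium trifluoromethanesulfonate | c1ccccc1COc1ccc(-c2cc(-c3c(OCc5ccccc5)cc(OCc5ccccc5)c4c3O[C@H](c3ccc(OCc5ccccc5)c(OCc5ccccc5)c3)[C@H](OCc5ccccc5)C4)c3ccc(OCc5ccccc5)cc3[o+]2)cc1.[O-]S(=O)(=O)C(F)(F)F
F4 | step 7 | 7-(benzyloxy)-2-[4-(benzyloxy)phenyl]-4-[(2R,3R)-3,5,7-tris(benzyloxy)-2-[3,4-bis(benzyloxy)phenyl]chroman-8-yl]-2H-chromen-2-ol, mixture of C2 epimers | c1ccccc1COc1ccc(C2(O)C=C(c3c(OCc5ccccc5)cc(OCc5ccccc5)c4c3O[C@H](c3ccc(OCc5ccccc5)c(OCc5ccccc5)c3)[C@H](OCc5ccccc5)C4)c3ccc(OCc5ccccc5)cc3O2)cc1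
F5 | step 9 | (2R,3R)-3,5,7-tris(benzyloxy)-2-[3,4-bis(benzyloxy)phenyl]-8-[(2S,4S)-7-(benzyloxy)-2-[4-(benzyloxy)phenyl]chroman-4-yl]chromane | c1ccccc1COc1ccc([C@@H]2C[C@H](c3c(OCc5ccccc5)cc(OCc5ccccc5)c4c3O[C@H](c3ccc(OCc5ccccc5)c(OCc5ccccc5)c3)[C@H](OCc5ccccc5)C4)c3ccc(OCc5ccccc5)cc3O2)cc1
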